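- The closed vessel you ask about holds the birch charge, and its readings end at 5.00 h, so for 12 h I solve both ends and join them.

| setting | birch | cedar | flask |
|---|---|---|---|
| substrate | 20 mM | 20 mM | 20 mM |
| reagent | 26 mM | 52 mM | 26.0 mM |
| remark | the very flask that is asked about, followed so far | run made earlier |  |
| time |  |  | 12 h |

- birch (time / h: substrate / %, target / %, isomer of the product / %): 0.833: 93, 6, 0; 1.50: 93, 5, 1; 2.50: 87, 10, 3; 3.00: 81, 12, 3; 4.00: 81, 16, 0; 5.00: 77, 22, 4
- cedar (time / h: substrate / %, target / %, isomer of the product / %): 1.00: 89, 9, 4; 1.50: 86, 15, 2; 2.50: 73, 20, 5; 4.00: 63, 31, 5; 8.00: 46, 47, 6; 12.0: 39, 48, 10

(scatter of a reading: 1.5 percentage points)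

* which holds at 12 h: what has brought the reaction to rest, or that it has not come to rest (all of the substrate has reacted / it is still moving / forward and back rates have come level / the reagent has run out first)
* conversion of substrate at 12 h
* amount of target at 12 h, in percent of the substrate charged
* amount of isomer of the product at 12 h, in percent of the substrate charged

- the analysis behind the earlier runs scatters by 1.5 percentage points, standard deviation
- reactions considered so far: substrate -> side product; target <-> isomer of the product; substrate + reagent <-> target
- the reaction counts as stopped when no species that holds the substrate changes by six tenths of a point or more over the second half of the time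

- For the start, cedar's substrate reads 73% after 2.50 h; taken as a pseudo-first-order decay of substrate with reagent held at its charge, this reading gives the forward constant k_f = 0.00242 /mM/h.
- For the end, cedar's substrate still falls from 46% to 39% between 8.00 h and 12.0 h, around means of 42.5% substrate and 55.5% target plus isomer. Forward rate minus that net fall leaves the back rate, so I read K, forward over back constant with target and isomer counted together, as 0.0547 /mM, with the scatter of those readings.
- For this flask, side product aside, that K gives 47.4%: the rest share x∞, the converted fraction at which forward and back rates come level.
- To join the ends, I let conversion climb exponentially towards x∞ at λ, the starting rate over x∞, here 0.133 /h. My estimate for this flask is then 37.8% conversion. Cedar's late readings give an isomer share of 14.4%, and if I carry that reading over, my estimate splits into 32.4% target and 5.44% isomer. By this join the second half gains 12 percentage points, against the stopping limit of 0.6 points, and I commit to a flask still moving.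
- Your forecast reads it is still moving, with 39% conversion, 32% target and 5% isomer, on cedar's flat target, “which suggests a reversible step”; it puts equilibrium at about 45% total product, and my x∞ is 47.4%.
- The flask gives it is still moving, with 38.5% conversion, 31.8% target and 6.00% isomer, so the forecast holds.

    substrate → side product (k = 8.20 × 10⁻⁴ /h)
    target ⇌ isomer of the product (K = 0.190, k = 0.820 /h)
    substrate + reagent ⇌ target (K = 43.0 /M, k = 2.80 /M/h)

- The relaxation half-life of the making step, both ways together, is 4.58 h at 12.0 h, shorter than 12 h, and the flask's conversion stands at 81.2% of my x∞. With the other settings held, target has moved by 5 points at 20.9 mM or 31.7 mM of reagent, or at 8.00 h or 22.2 h, and a run showing such a move is what would part it from the forecast's 32%.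
- With 65 mM of reagent, x∞ becomes 73.3%, and the join gives 67.7%; that neighbour computes to 67.5% conversion.

The data were generated by integration for substances that don't exist.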